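Two end amounts of E and one choice between them are asked, and the givens fold into one number.

| flask | G | Q | remark | time |
|---|---|---|---|---|
| cedar | 35 mM | 26 mM | run made earlier |  |
| ash | 35 mM | 42 mM | run made earlier |  |
| elm | 31 mM | 38.5 mM | run made earlier |  |
| Sunday's | 25 mM | 60.0 mM |  | 0.40 h |
| Wednesday's | 35 mM | 38.5 mM |  | 1.5 h |

- cedar (time / min: E / %, G / %): 10.0: 24.3, 36.6; 20.0: 37.1, 14.2; 25.0: 39.6, 9.3; 40.0: 42.2, 4.4; 50.0: 42.3, 4.4; 60.0: 41.4, 4.0
- ash (time / min: E / %, G / %): 10.0: 35.8, 30.0; 20.0: 57.2, 0; 25.0: 60.2, 1.0; 40.0: 62.4, 0.3; 50.0: 63.2, 0.8; 60.0: 63.9, 0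
- elm (time / min: E / %, G / %): 5.00: 18.8, 51.8; 10.0: 37.9, 23.0; 20.0: 58.9, 0.1; 30.0: 63.7, 0.6; 60.0: 66.5, 0.9

(readings scatter by 0.5 percentage points)

- G is a solid; its amount is given per volume of the solution
- steps that have been proposed: G <-> J; Q -> Z; J + Q -> E
- at the start none of G is in solution
- what has only dissolved of G counts as not reacted

- which of the two ends with the higher amount of E, in percent of the G charged ("neither" if they lie within 2 percentage points) (Sunday's / Wednesday's / neither)
- E at the end, in percent of the G charged, Sunday's
- E at the end, in percent of the G charged, Wednesday's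

At its last reading the elm run holds 0.535 mole of E per mole of Q charged; call this φ, the share of charged Q that reaches E rather than Z. Folded with a flask's charges it gives N = φ·Q/G, the fraction of charged G that the charged Q carries to E if φ holds in that flask, so an N below one reads Q as the limiting reagent.

N is tested on two earlier runs. For the ash run N is 64.3% against a last reading of 63.9%, a gap of 0.35 percentage points, while the last reading of the cedar run stands 1.6 points above its N, with a scatter of 0.5 points per reading, so φ is a reading with some drift.

Wednesday's has N = 58.9%, although Q stands at 1.10 equivalents, and the elm run gained 2.8 points between 30.0 min and 60.0 min, so the reckoning here for Wednesday's at 90 min is that same figure.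

Sunday's has N = 1.29, which gives no figure for E, so one number is not enough there and the clock must enter. Sunday's 24 min lies between the elm readings at 20.0 min and 30.0 min, when that run stood at 88.6% and 95.8% of its last reading, and borrowing those shares puts Sunday's E in that range, higher than Wednesday's.

The forecast named Sunday's, with 95% for Sunday's and 65% for Wednesday's, the latter higher than the reckoning here, holding that in Wednesday's “Q runs out first”.

Sunday's ends at 89.2% and Wednesday's at 59.5%, so the higher E stands in Sunday's.

    G ⇌ J, rate k1*(cs1 - [J]) while solid is left; crystals form when [J] > cs1 (solubility = 19.0 mM, k = 0.00380 s⁻¹)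
    Q → Z (k = 8.10 × 10⁻⁴ s⁻¹)
    J + Q → E (k = 0.100 M⁻¹ s⁻¹)

In Wednesday's at 1.50 h, Q stands at 0% of its charge beside 17.7 mM of Z, and the E reached makes φ there 0.541, against 0.535 carried from the elm run. A further flask, like Wednesday's but charged with 9.6 mM of Q, has N = 14.7%, and it gives 16.0% of E with 29.7% of G still solid.

The data were computed with made-up constants, and the scatter is random.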